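**Plan**

1. Hydroazulene locants: C1 (OAc), C3 (OH, i‑Pr), C3a–H, C4 (aroyloxy), C5=C6(Me)–C7(=O), C8, C8a (Me). Retrosynthetic cuts, in order: phenol silyl ether and C4 ester C–O; ring bond C6–C7; C4–C5; C3–isopropyl; C8a–C8; C3a–C4; C8a–methyl.
2. Enabling feature: in the seven‑membered ring the C4 oxygen and the C7 carbonyl are 1,4‑related across C5=C6. Tying C4–O to C7 gives a six‑membered lactone (O, C7, C8, C8a, C3a, C4) that carries the C5=C6 unit on C4, so a C6 carbanion can reach C7 across that lactone.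
3. Forward: the cyclopentane comes from (S)‑4‑silyloxycyclopentenone 1 by α‑methylation, vinyl conjugate addition and enolate alkylation with bromoacetate, followed by redox adjustment and isopropyl addition; the δ‑lactone is a temporary second ring.
4. The seven‑membered carbocycle is closed last by iodine–lithium exchange and transannular acyl transfer, which consumes the lactone, delivers the enone at its final oxidation level and frees C4–OH for the aryl ester.
5. Stereochemistry: the silyloxy carbon of 1 relays to C3a and then C8a (each anti) and is later oxidised; C1 comes from CBS reduction, C3 from addition anti to the C3a substituent, C4 from chelation‑controlled alkynylation.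

Key step: step 14

**Route**

Step 1
Reactants: 1 (S)-4-[(tert-butyldimethylsilyl)oxy]cyclopent-2-en-1-one
Product: 2 (S)-4-[(tert-butyldimethylsilyl)oxy]-2-iodocyclopent-2-en-1-one
Conditions: I2, pyridine, CH2Cl2, 0 °C to rt
Reagents that add atoms: iodine, II
Why: α-Iodination of the enone by the pyridine/iodine addition–elimination sequence (Baylis–Hillman-type) is routine for 4-silyloxycyclopentenones and leaves the silyloxy stereocentre untouched.

Step 2
Reactants: 2 (S)-4-[(tert-butyldimethylsilyl)oxy]-2-iodocyclopent-2-en-1-one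
Product: 3 (S)-4-[(tert-butyldimethylsilyl)oxy]-2-methylcyclopent-2-en-1-one
Conditions: Me4Sn, Pd2(dba)3 (5 mol%), AsPh3, CuI, NMP, 60 °C
Reagents that add atoms: tetramethylstannane, C[Sn](C)(C)C
Why: Stille coupling of an α-iodoenone runs under neutral conditions, so the future C8a methyl group is installed without base-induced loss of the γ-silyloxy group.

Step 3
Reactants: 3 (S)-4-[(tert-butyldimethylsilyl)oxy]-2-methylcyclopent-2-en-1-one
Product: 4 tert-butyldimethyl{[(1S,2S)-3-methyl-4-[(trimethylsilyl)oxy]-2-vinylcyclopent-3-en-1-yl]oxy}silane (vinyl trans to OTBS)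
Conditions: CH2=CHMgBr, CuBr·SMe2 (10 mol%), TMSCl, HMPA, THF, −78 °C; Et3N
Reagents that add atoms: vinylmagnesium bromide, C=C[Mg]Br; chlorotrimethylsilane, C[Si](C)(C)Cl
Why: Copper-catalysed, TMSCl-accelerated conjugate addition delivers the vinyl group anti to the silyloxy substituent, which sets C3a, and traps the enolate regiospecifically as its silyl enol ether.

Step 4
Reactants: 4 tert-butyldimethyl{[(1S,2S)-3-methyl-4-[(trimethylsilyl)oxy]-2-vinylcyclopent-3-en-1-yl]oxy}silane
Product: 6 methyl 2-[(1S,2S,3S)-3-[(tert-butyldimethylsilyl)oxy]-1-methyl-5-oxo-2-vinylcyclopentyl]acetate, via lithium enolate 5 (not isolated)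
Conditions: MeLi, THF, 0 °C; then BrCH2CO2Me, HMPA, −78 to −20 °C
Reagents that add atoms: methyl bromoacetate, COC(=O)CBr
Why: Si–O cleavage by MeLi regenerates the tetrasubstituted lithium enolate without equilibration, and its alkylation by the activated bromide occurs anti to the adjacent vinyl group (trans-2,3-dialkylation of cyclopentanone enolates), which sets the quaternary C8a with methyl cis to vinyl.

Step 5
Reactants: 6 methyl 2-[(1S,2S,3S)-3-[(tert-butyldimethylsilyl)oxy]-1-methyl-5-oxo-2-vinylcyclopentyl]acetate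
Product: 7 methyl 2-[(1S,2S,3S,5S)-3-[(tert-butyldimethylsilyl)oxy]-5-hydroxy-1-methyl-2-vinylcyclopentyl]acetate
Conditions: (R)-2-methyl-CBS-oxazaborolidine (0.5 equiv), catecholborane, toluene, −78 to −40 °C
Reagents that add atoms: none
Why: Corey–Bakshi–Shibata reduction differentiates the quaternary from the methylene flank of the ketone, so the (R)-catalyst should deliver hydride to the face anti to the angular methyl group and set C1 as the (S)-carbinol (OH cis to methyl), while catecholborane spares the ester and the alkene.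

Step 6
Reactants: 7 methyl 2-[(1S,2S,3S,5S)-3-[(tert-butyldimethylsilyl)oxy]-5-hydroxy-1-methyl-2-vinylcyclopentyl]acetate
Product: 8 methyl 2-[(1S,2S,3S,5S)-5-acetoxy-3-[(tert-butyldimethylsilyl)oxy]-1-methyl-2-vinylcyclopentyl]acetate
Conditions: Ac2O, DMAP, pyridine, CH2Cl2, rt
Reagents that add atoms: acetic anhydride, CC(=O)OC(C)=O
Why: DMAP-catalysed acetylation of the only free hydroxyl installs the C1 acetate of the target, which is neopentylic and should survive the later low-temperature organometallic steps.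

Step 7
Reactants: 8 methyl 2-[(1S,2S,3S,5S)-5-acetoxy-3-[(tert-butyldimethylsilyl)oxy]-1-methyl-2-vinylcyclopentyl]acetate
Product: 9 methyl 2-[(1S,2S,3S,5S)-5-acetoxy-3-hydroxy-1-methyl-2-vinylcyclopentyl]acetate
Conditions: HF·pyridine, pyridine, THF, 0 °C to rt
Reagents that add atoms: none
Why: Fluoride cleaves the secondary silyl ether under mildly acidic conditions that leave both esters intact and avoid alkoxide-induced lactonisation onto the cis acetic ester chain.

Step 8
Reactants: 9 methyl 2-[(1S,2S,3S,5S)-5-acetoxy-3-hydroxy-1-methyl-2-vinylcyclopentyl]acetate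
Product: 10 methyl 2-[(1S,2S,5S)-5-acetoxy-1-methyl-3-oxo-2-vinylcyclopentyl]acetate
Conditions: Dess–Martin periodinane, NaHCO3, CH2Cl2, 0 °C to rt
Reagents that add atoms: none
Why: Dess–Martin oxidation is fast and non-basic, so the β-acetoxy, α-vinyl ketone should form without β-elimination or epimerisation at C3a.

Step 9
Reactants: 10 methyl 2-[(1S,2S,5S)-5-acetoxy-1-methyl-3-oxo-2-vinylcyclopentyl]acetate
Product: 11 methyl 2-[(1S,2S,3S,5S)-5-acetoxy-3-hydroxy-3-isopropyl-1-methyl-2-vinylcyclopentyl]acetate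
Conditions: i-PrMgCl, CeCl3, THF, −78 °C
Reagents that add atoms: isopropylmagnesium chloride, CC(C)[Mg]Cl
Why: The weakly basic, oxophilic organocerium reagent adds 1,2 to the enolisable ketone faster than to the esters and approaches anti to the adjacent vinyl group and to the cis-1,3 acetoxy group, which sets C3 with the hydroxyl cis to the C3a substituent.

Step 10
Reactants: 11 methyl 2-[(1S,2S,3S,5S)-5-acetoxy-3-hydroxy-3-isopropyl-1-methyl-2-vinylcyclopentyl]acetate
Product: 12 methyl 2-[(1S,2S,3S,5S)-5-acetoxy-2-formyl-3-hydroxy-3-isopropyl-1-methylcyclopentyl]acetate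
Conditions: O3, CH2Cl2, −78 °C; then PPh3, −78 °C to rt
Reagents that add atoms: ozone, O=[O+][O-]
Why: Ozonolysis with reductive work-up cleaves the only C=C bond to the C4 aldehyde under neutral conditions that spare the β-hydroxy aldehyde from retro-aldol cleavage.

Step 11
Reactants: 12 methyl 2-[(1S,2S,3S,5S)-5-acetoxy-2-formyl-3-hydroxy-3-isopropyl-1-methylcyclopentyl]acetate
Product: 14 (1S,4aS,5S,7S,7aR)-7-hydroxy-7-isopropyl-4a-methyl-3-oxo-1-(prop-1-yn-1-yl)octahydrocyclopenta[c]pyran-5-yl acetate, via hydroxy ester 13 (not isolated)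
Conditions: CH3C≡CMgBr (3.5 equiv), THF, −78 to 0 °C; then PPTS (cat.), CH2Cl2, rt
Reagents that add atoms: 1-propynylmagnesium bromide, CC#C[Mg]Br
Why: The aldehyde, held in a six-membered magnesium chelate with the cis tertiary alkoxide, is attacked from the face away from the quaternary C8a (also the Felkin–Anh face), which sets C4, and the new alkoxide then closes the trans-fused δ-lactone onto the methyl ester, an alkynyl Grignard reagent being too weak a nucleophile to attack the ester groups.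

Step 12
Reactants: 14 (1S,4aS,5S,7S,7aR)-7-hydroxy-7-isopropyl-4a-methyl-3-oxo-1-(prop-1-yn-1-yl)octahydrocyclopenta[c]pyran-5-yl acetate
Product: 15 (1S,4aS,5S,7S,7aR)-7-hydroxy-7-isopropyl-4a-methyl-3-oxo-1-[(Z)-2-(triethylsilyl)prop-1-en-1-yl]octahydrocyclopenta[c]pyran-5-yl acetate
Conditions: Et3SiH, [Cp*Ru(MeCN)3]PF6 (5 mol%), CH2Cl2, 0 °C to rt
Reagents that add atoms: triethylsilane, CC[SiH](CC)CC
Why: Cationic ruthenium-catalysed hydrosilylation adds H and Si trans across internal alkynes and places silicon on the carbon distal to a propargylic oxygen, which should give the (Z)-vinylsilane with silicon on C6 cis to C4 while tolerating the free alcohol, the acetate and the lactone.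

Step 13
Reactants: 15 (1S,4aS,5S,7S,7aR)-7-hydroxy-7-isopropyl-4a-methyl-3-oxo-1-[(Z)-2-(triethylsilyl)prop-1-en-1-yl]octahydrocyclopenta[c]pyran-5-yl acetate
Product: 16 (1S,4aS,5S,7S,7aR)-7-hydroxy-1-[(Z)-2-iodoprop-1-en-1-yl]-7-isopropyl-4a-methyl-3-oxooctahydrocyclopenta[c]pyran-5-yl acetate
Conditions: NIS, (CF3)2CHOH, 0 °C
Reagents that add atoms: N-iodosuccinimide, O=C1CCC(=O)N1I
Why: Iododesilylation in hexafluoroisopropanol proceeds by ipso attack of iodonium and loss of silicon from the β-silyl cation with retention of alkene geometry, which gives the (Z)-alkenyl iodide needed for ring closure.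

Step 14
Reactants: 16 (1S,4aS,5S,7S,7aR)-7-hydroxy-1-[(Z)-2-iodoprop-1-en-1-yl]-7-isopropyl-4a-methyl-3-oxooctahydrocyclopenta[c]pyran-5-yl acetate
Product: 19 (1S,3S,3aR,4R,8aS)-3,4-dihydroxy-3-isopropyl-6,8a-dimethyl-7-oxo-1,2,3,3a,4,7,8,8a-octahydroazulen-1-yl acetate, via alkenyllithium 17 (not isolated), via bridged lithium hemiketalate 18 (not isolated)
Conditions: t-BuLi (3.1 equiv), THF/Et2O/pentane, −100 to −78 °C; then sat. aq. NH4Cl, −78 °C to rt
Reagents that add atoms: none
Why: After the first equivalent of t-BuLi has deprotonated the C3 hydroxyl, iodine–lithium exchange gives alkenyllithium 17, whose C6 carbanion adds across the lactone ring to the carbonyl carbon C7 to give the bridged lithium hemiketalate 18, and protonation collapses 18 by cleavage of the C7–O(ring) bond to the C7 ketone conjugated with C5=C6 and the free C4 hydroxyl. The closest known reaction type is the Parham cyclisation, halogen–lithium exchange followed by intramolecular acyl substitution at an ester or lactone, which has a reductive counterpart in samarium diiodide-promoted ring expansions of halo-lactones through bicyclic hemiketals. The seven-membered carbocycle (C3a, C4, C5, C6, C7, C8, C8a) is closed at C6–C7 by a 5-exo-trig addition that first forms the 2,5-dihydrofuran ring of the 8-oxabicyclo[3.2.1]oct-6-ene 18, the (Z)-alkene placing C6 cis to C4 and the trans-fused lactone holding the alkenyl group axial, 1,3 to C7. No stereocentre is created in 19 (the hemiketal carbon of 18 is transient), C4 keeps its configuration because its C–O bond is not broken, and only the C4 epimer with an axial alkenyl group can close, so the step also filters the C4 configuration. The step needs exchange and cyclisation to outrun attack of t-BuLi on the lactone and acetate carbonyls and enolisation of the lactone: iodine–lithium exchange at −100 °C is close to diffusion-controlled, the addition is intramolecular through a five-membered transition state, the acetate is neopentylic, and the tetrahedral alkoxide 18 shields the new ketone from over-addition until work-up.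

Step 15
Reactants: 20 4-hydroxybenzoic acid
Product: 22 4-[(tert-butyldimethylsilyl)oxy]benzoic acid, via bis-silyl ester 21 (not isolated)
Conditions: TBSCl (2.2 equiv), imidazole, DMF, rt; then AcOH, THF, H2O, rt
Reagents that add atoms: tert-butyldimethylsilyl chloride, CC(C)(C)[Si](C)(C)Cl
Why: Exhaustive silylation followed by selective hydrolysis of the labile silyl ester is the standard route to the phenol-protected acid.

Step 16
Reactants: 19 (1S,3S,3aR,4R,8aS)-3,4-dihydroxy-3-isopropyl-6,8a-dimethyl-7-oxo-1,2,3,3a,4,7,8,8a-octahydroazulen-1-yl acetate; 22 4-[(tert-butyldimethylsilyl)oxy]benzoic acid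
Product: 23 (1S,3S,3aR,4R,8aS)-1-acetoxy-3-hydroxy-3-isopropyl-6,8a-dimethyl-7-oxo-1,2,3,3a,4,7,8,8a-octahydroazulen-4-yl 4-[(tert-butyldimethylsilyl)oxy]benzoate
Conditions: DCC, DMAP, CH2Cl2, 0 °C to rt
Reagents that add atoms: none
Why: Steglich esterification acylates the only secondary hydroxyl (the allylic C4–OH) with retention, the tertiary C3–OH being unreactive.

Step 17
Reactants: 23 (1S,3S,3aR,4R,8aS)-1-acetoxy-3-hydroxy-3-isopropyl-6,8a-dimethyl-7-oxo-1,2,3,3a,4,7,8,8a-octahydroazulen-4-yl 4-[(tert-butyldimethylsilyl)oxy]benzoate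
Product: 24 (1S,3S,3aR,4R,8aS)-1-acetoxy-3-hydroxy-3-isopropyl-6,8a-dimethyl-7-oxo-1,2,3,3a,4,7,8,8a-octahydroazulen-4-yl 4-hydroxybenzoate
Conditions: TBAF, AcOH, THF, 0 °C
Reagents that add atoms: none
Why: Buffered fluoride cleaves the aryl silyl ether selectively, and the acetate, the benzoate and the γ-acyloxy enone should be stable to these near-neutral conditions.

**Compound list**

1 | (S)-4-[(tert-butyldimethylsilyl)oxy]cyclopent-2-en-1-one | O=C1C[C@H](O[Si](C)(C)C(C)(C)C)C=C1 | starting material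
2 | (S)-4-[(tert-butyldimethylsilyl)oxy]-2-iodocyclopent-2-en-1-one | O=C1C[C@H](O[Si](C)(C)C(C)(C)C)C=C1I | intermediate
3 | (S)-4-[(tert-butyldimethylsilyl)oxy]-2-methylcyclopent-2-en-1-one | O=C1C[C@H](O[Si](C)(C)C(C)(C)C)C=C1C | intermediate
4 | tert-butyldimethyl{[(1S,2S)-3-methyl-4-[(trimethylsilyl)oxy]-2-vinylcyclopent-3-en-1-yl]oxy}silane | C[Si](C)(C)OC1=C(C)[C@H](C=C)[C@@H](O[Si](C)(C)C(C)(C)C)C1 | intermediate
5 | lithium (3S,4S)-4-[(tert-butyldimethylsilyl)oxy]-2-methyl-3-vinylcyclopent-1-en-1-olate | [Li]OC1=C(C)[C@H](C=C)[C@@H](O[Si](C)(C)C(C)(C)C)C1 | intermediate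
6 | methyl 2-[(1S,2S,3S)-3-[(tert-butyldimethylsilyl)oxy]-1-methyl-5-oxo-2-vinylcyclopentyl]acetate | O=C1C[C@H](O[Si](C)(C)C(C)(C)C)[C@@H](C=C)[C@]1(C)CC(=O)OC | intermediate
7 | methyl 2-[(1S,2S,3S,5S)-3-[(tert-butyldimethylsilyl)oxy]-5-hydroxy-1-methyl-2-vinylcyclopentyl]acetate | O[C@H]1C[C@H](O[Si](C)(C)C(C)(C)C)[C@@H](C=C)[C@]1(C)CC(=O)OC | intermediate
8 | methyl 2-[(1S,2S,3S,5S)-5-acetoxy-3-[(tert-butyldimethylsilyl)oxy]-1-methyl-2-vinylcyclopentyl]acetate | CC(=O)O[C@H]1C[C@H](O[Si](C)(C)C(C)(C)C)[C@@H](C=C)[C@]1(C)CC(=O)OC | intermediate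
9 | methyl 2-[(1S,2S,3S,5S)-5-acetoxy-3-hydroxy-1-methyl-2-vinylcyclopentyl]acetate | CC(=O)O[C@H]1C[C@H](O)[C@@H](C=C)[C@]1(C)CC(=O)OC | intermediate
10 | methyl 2-[(1S,2S,5S)-5-acetoxy-1-methyl-3-oxo-2-vinylcyclopentyl]acetate | CC(=O)O[C@H]1CC(=O)[C@@H](C=C)[C@]1(C)CC(=O)OC | intermediate
11 | methyl 2-[(1S,2S,3S,5S)-5-acetoxy-3-hydroxy-3-isopropyl-1-methyl-2-vinylcyclopentyl]acetate | CC(=O)O[C@H]1C[C@](O)(C(C)C)[C@@H](C=C)[C@]1(C)CC(=O)OC | intermediate
12 | methyl 2-[(1S,2S,3S,5S)-5-acetoxy-2-formyl-3-hydroxy-3-isopropyl-1-methylcyclopentyl]acetate | CC(=O)O[C@H]1C[C@](O)(C(C)C)[C@@H](C=O)[C@]1(C)CC(=O)OC | intermediate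
13 | methyl 2-[(1S,2R,3S,5S)-5-acetoxy-3-hydroxy-2-[(S)-1-hydroxybut-2-yn-1-yl]-3-isopropyl-1-methylcyclopentyl]acetate (formed as its bromomagnesium alkoxide) | CC(=O)O[C@H]1C[C@](O)(C(C)C)[C@@H]([C@H](O)C#CC)[C@]1(C)CC(=O)OC | intermediate
14 | (1S,4aS,5S,7S,7aR)-7-hydroxy-7-isopropyl-4a-methyl-3-oxo-1-(prop-1-yn-1-yl)octahydrocyclopenta[c]pyran-5-yl acetate | CC(=O)O[C@H]1C[C@](O)(C(C)C)[C@H]2[C@@H](C#CC)OC(=O)C[C@]12C | intermediate
15 | (1S,4aS,5S,7S,7aR)-7-hydroxy-7-isopropyl-4a-methyl-3-oxo-1-[(Z)-2-(triethylsilyl)prop-1-en-1-yl]octahydrocyclopenta[c]pyran-5-yl acetate | CC(=O)O[C@H]1C[C@](O)(C(C)C)[C@H]2[C@@H](/C=C(/C)[Si](CC)(CC)CC)OC(=O)C[C@]12C | intermediate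
16 | (1S,4aS,5S,7S,7aR)-7-hydroxy-1-[(Z)-2-iodoprop-1-en-1-yl]-7-isopropyl-4a-methyl-3-oxooctahydrocyclopenta[c]pyran-5-yl acetate | CC(=O)O[C@H]1C[C@](O)(C(C)C)[C@H]2[C@@H](/C=C(/C)I)OC(=O)C[C@]12C | intermediate
17 | alkenyllithium: lactone 16 with iodine replaced by lithium (Z geometry kept) and the tertiary hydroxyl as its lithium alkoxide | CC(=O)O[C@H]1C[C@](O[Li])(C(C)C)[C@H]2[C@@H](/C=C(/C)[Li])OC(=O)C[C@]12C | intermediate
18 | bridged lithium hemiketalate: 8-oxabicyclo[3.2.1]oct-6-ene whose ring oxygen bridges C4 and C7 of the hydroazulene, C7 and C3 carrying O–Li | CC(=O)O[C@H]1C[C@](O[Li])(C(C)C)[C@H]2[C@H]3C=C(C)[C@](O[Li])(O3)C[C@]12C | intermediate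
19 | (1S,3S,3aR,4R,8aS)-3,4-dihydroxy-3-isopropyl-6,8a-dimethyl-7-oxo-1,2,3,3a,4,7,8,8a-octahydroazulen-1-yl acetate | CC(=O)O[C@H]1C[C@](O)(C(C)C)[C@H]2[C@H](O)C=C(C)C(=O)C[C@]12C | intermediate
20 | 4-hydroxybenzoic acid | O=C(O)c1ccc(O)cc1 | starting material
21 | tert-butyldimethylsilyl 4-[(tert-butyldimethylsilyl)oxy]benzoate | CC(C)(C)[Si](C)(C)OC(=O)c1ccc(O[Si](C)(C)C(C)(C)C)cc1 | intermediate
22 | 4-[(tert-butyldimethylsilyl)oxy]benzoic acid | CC(C)(C)[Si](C)(C)Oc1ccc(C(=O)O)cc1 | intermediate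
23 | (1S,3S,3aR,4R,8aS)-1-acetoxy-3-hydroxy-3-isopropyl-6,8a-dimethyl-7-oxo-1,2,3,3a,4,7,8,8a-octahydroazulen-4-yl 4-[(tert-butyldimethylsilyl)oxy]benzoate | CC(=O)O[C@H]1C[C@](O)(C(C)C)[C@H]2[C@H](OC(=O)c3ccc(O[Si](C)(C)C(C)(C)C)cc3)C=C(C)C(=O)C[C@]12C | intermediate
24 | (1S,3S,3aR,4R,8aS)-1-acetoxy-3-hydroxy-3-isopropyl-6,8a-dimethyl-7-oxo-1,2,3,3a,4,7,8,8a-octahydroazulen-4-yl 4-hydroxybenzoate | CC(=O)O[C@H]1C[C@](O)(C(C)C)[C@H]2[C@H](OC(=O)c3ccc(O)cc3)C=C(C)C(=O)C[C@]12C | target

**Step count and risks**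

Total step count: 17. Longest linear sequence: 16 steps (steps 1–14, 16 and 17, from 1 to 24).

Steps most likely to fail:

Step 14. Addition of t-BuLi to the lactone or acetate carbonyl, or proton transfer from the lactone α-methylene to the alkenyllithium (net loss of iodine without cyclisation), may compete with transannular acyl transfer. The fallback closes the ring by olefin metathesis instead; it sets out from aldehyde 12 and comes back at 19. Chelation-controlled addition of CH2=CHMgBr (THF, −78 °C) and PPTS-catalysed lactonisation should give (1R,4aS,5S,7S,7aR)-7-hydroxy-7-isopropyl-4a-methyl-3-oxo-1-vinyloctahydrocyclopenta[c]pyran-5-yl acetate F1. CH2=C(CH3)MgBr (THF, −78 °C) should open the lactone to (1S,2S,3R,4S)-4-hydroxy-3-[(R)-1-hydroxyprop-2-en-1-yl]-4-isopropyl-2-methyl-2-(3-methyl-2-oxobut-3-en-1-yl)cyclopentyl acetate F2. Ring-closing metathesis of F2 with second-generation Grubbs catalyst (toluene, 80 °C) would then form C5=C6 and give 19.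

Step 9. Enolisation of ketone 10 by the basic reagent, with β-elimination of the acetate, or acyl attack on the acetate may compete with carbonyl addition. The fallback carries the C1 oxygen as a silyl ether through the oxidation and addition; it sets out from alcohol 7 and comes back at 11. Silylation (TIPSOTf, 2,6-lutidine, CH2Cl2) should give methyl 2-[(1S,2S,3S,5S)-3-[(tert-butyldimethylsilyl)oxy]-1-methyl-5-[(triisopropylsilyl)oxy]-2-vinylcyclopentyl]acetate F3. Selective cleavage of the less hindered TBS ether (HF·pyridine, THF, 0 °C) should give methyl 2-[(1S,2S,3S,5S)-3-hydroxy-1-methyl-5-[(triisopropylsilyl)oxy]-2-vinylcyclopentyl]acetate F4. Dess–Martin oxidation should give methyl 2-[(1S,2S,5S)-1-methyl-3-oxo-5-[(triisopropylsilyl)oxy]-2-vinylcyclopentyl]acetate F5. Addition of i-PrMgCl/CeCl3 (THF, −78 °C) should give methyl 2-[(1S,2S,3S,5S)-3-hydroxy-3-isopropyl-1-methyl-5-[(triisopropylsilyl)oxy]-2-vinylcyclopentyl]acetate F6. TBAF (THF) should give methyl 2-[(1S,2S,3S,5S)-3,5-dihydroxy-3-isopropyl-1-methyl-2-vinylcyclopentyl]acetate F7. Acetylation of the secondary hydroxyl only (Ac2O, pyridine, DMAP) would return 11.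

Step 5. Facial selectivity may be poor, or the reduction slow, if the intrinsic bias of the hindered ketone opposes the catalyst. The fallback uses hydroxyl-directed reduction; it sets out from ketone 6 and comes back at 7. Desilylation (HF·pyridine, THF) should give methyl 2-[(1S,2S,3S)-3-hydroxy-1-methyl-5-oxo-2-vinylcyclopentyl]acetate F8. Evans–Saksena reduction (Me4NBH(OAc)3, AcOH/MeCN, −20 °C) delivers hydride intramolecularly from the face of the ring hydroxyl and should give the anti-1,3-diol methyl 2-[(1S,2S,3S,5S)-3,5-dihydroxy-1-methyl-2-vinylcyclopentyl]acetate F9. Selective silylation of the less hindered ring hydroxyl (TBSCl, imidazole, DMF, 0 °C) would return 7.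

**Further compounds**

F1 | step 14 | (1R,4aS,5S,7S,7aR)-7-hydroxy-7-isopropyl-4a-methyl-3-oxo-1-vinyloctahydrocyclopenta[c]pyran-5-yl acetate | CC(=O)O[C@H]1C[C@](O)(C(C)C)[C@H]2[C@@H](C=C)OC(=O)C[C@]12C
F2 | step 14 | (1S,2S,3R,4S)-4-hydroxy-3-[(R)-1-hydroxyprop-2-en-1-yl]-4-isopropyl-2-methyl-2-(3-methyl-2-oxobut-3-en-1-yl)cyclopentyl acetate | CC(=O)O[C@H]1C[C@](O)(C(C)C)[C@@H]([C@H](O)C=C)[C@]1(C)CC(=O)C(C)=C
F3 | step 9 | methyl 2-[(1S,2S,3S,5S)-3-[(tert-butyldimethylsilyl)oxy]-1-methyl-5-[(triisopropylsilyl)oxy]-2-vinylcyclopentyl]acetate | CC(C)[Si](C(C)C)(C(C)C)O[C@H]1C[C@H](O[Si](C)(C)C(C)(C)C)[C@@H](C=C)[C@]1(C)CC(=O)OC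
F4 | step 9 | methyl 2-[(1S,2S,3S,5S)-3-hydroxy-1-methyl-5-[(triisopropylsilyl)oxy]-2-vinylcyclopentyl]acetate | CC(C)[Si](C(C)C)(C(C)C)O[C@H]1C[C@H](O)[C@@H](C=C)[C@]1(C)CC(=O)OC
F5 | step 9 | methyl 2-[(1S,2S,5S)-1-methyl-3-oxo-5-[(triisopropylsilyl)oxy]-2-vinylcyclopentyl]acetate | CC(C)[Si](C(C)C)(C(C)C)O[C@H]1CC(=O)[C@@H](C=C)[C@]1(C)CC(=O)OC
F6 | step 9 | methyl 2-[(1S,2S,3S,5S)-3-hydroxy-3-isopropyl-1-methyl-5-[(triisopropylsilyl)oxy]-2-vinylcyclopentyl]acetate | CC(C)[Si](C(C)C)(C(C)C)O[C@H]1C[C@](O)(C(C)C)[C@@H](C=C)[C@]1(C)CC(=O)OC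
F7 | step 9 | methyl 2-[(1S,2S,3S,5S)-3,5-dihydroxy-3-isopropyl-1-methyl-2-vinylcyclopentyl]acetate | O[C@H]1C[C@](O)(C(C)C)[C@@H](C=C)[C@]1(C)CC(=O)OC
F8 | step 5 | methyl 2-[(1S,2S,3S)-3-hydroxy-1-methyl-5-oxo-2-vinylcyclopentyl]acetate | O=C1C[C@H](O)[C@@H](C=C)[C@]1(C)CC(=O)OC
F9 | step 5 | methyl 2-[(1S,2S,3S,5S)-3,5-dihydroxy-1-methyl-2-vinylcyclopentyl]acetate | O[C@H]1C[C@H](O)[C@@H](C=C)[C@]1(C)CC(=O)OC
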